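**Plan**
- Retrosynthesis: the side-chain O–acetyl bond and the C5 O–methyl bond are cut first; the quinone ring is then cut at C3–C4 and C5–C6 into an α-diketone (C6, C1, C2, C3 with the side chain) and an oxalyl unit (C4, C5).
- Enabling feature: the ring carries oxygen on C1, C2, C4 and C5, so it is the bis-enol of cyclohexane-1,2,4,5-tetraone. C3 and C6 are the only two α-carbons of a 2,3-diketone and C4/C5 are an oxalate, so one double Claisen condensation should give the ring at the quinone oxidation level with no redox step.
- Forward order: C12 Grignard + (R)-epichlorohydrin → (R)-epoxide; amide-enolate opening, O-benzylation and acetyl-anion addition → diketone; ring closure with dimethyl oxalate; mono-O-methylation; debenzylation; acetylation.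
- Stereochemistry: the single stereocentre comes from (R)-epichlorohydrin (chiral pool); its C–O bond is never broken afterwards.

Key step: step 5

Assumption: hydroxyquinones are drawn as the 2-hydroxy-1,4-dione tautomer (13 is one compound although two equivalent tautomers can be drawn); dodecylmagnesium bromide is taken as a commercial solution.

**Step 1**
Reactants: 1 (R)-epichlorohydrin; 2 dodecylmagnesium bromide
Product: 4 (R)-2-tridecyloxirane, via chlorohydrin 3 (not isolated)
Conditions: CuI (10 mol %), THF, −40 → 0 °C; then 5 M aq NaOH, MeOH, rt, same flask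
Reagents that add atoms: none
Why: Copper-catalysed Grignard opening of the epoxide at its unsubstituted carbon, followed by intramolecular Williamson closure of the chlorohydrin, should give the terminal epoxide; the C–O bond at the stereocentre is untouched, so (R)-1 gives (R)-4.

**Step 2**
Reactants: 4 (R)-2-tridecyloxirane; 5 4-acetylmorpholine
Product: 6 (R)-4-hydroxy-1-(morpholin-4-yl)heptadecan-1-one
Conditions: LDA (2.2 equiv), 5 (2.2 equiv), THF, −78 °C; then 4, −78 → 25 °C; H2O quench
Reagents that add atoms: none
Why: SN2 opening of a terminal epoxide at its CH2 carbon by the lithium enolate of an N,N-dialkylacetamide (amide-enolate epoxide alkylation) should give the γ-hydroxy amide without touching the stereocentre.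

**Step 3**
Reactants: 6 (R)-4-hydroxy-1-(morpholin-4-yl)heptadecan-1-one
Product: 7 (R)-4-(benzyloxy)-1-(morpholin-4-yl)heptadecan-1-one
Conditions: NaH, BnBr, Bu4NI (cat.), THF, 0 → 25 °C
Reagents that add atoms: benzyl bromide, BrCc1ccccc1
Why: Williamson etherification installs a benzyl ether that should survive methoxide (step 5) and acidic methanol (step 6) and keeps the side-chain oxygen from closing onto the quinone; the tertiary amide is not displaced by the alkoxide.

**Step 4**
Reactants: 7 (R)-4-(benzyloxy)-1-(morpholin-4-yl)heptadecan-1-one; 8 ethyl vinyl ether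
Product: 10 (R)-6-(benzyloxy)nonadecane-2,3-dione, via ethoxy enone 9 (not isolated)
Conditions: 8, t-BuLi, THF, −78 → 0 °C; then 7, −78 → 0 °C; then 1 M HCl, THF, rt
Reagents that add atoms: water, O
Why: 1-Ethoxyvinyllithium (an acetyl-anion equivalent) should add once to the morpholine amide through a stable tetrahedral intermediate (Weinreb-type ketone synthesis), and mild acid hydrolysis of the enol ether unmasks the 2,3-diketone.

**Step 5**
Reactants: 10 (R)-6-(benzyloxy)nonadecane-2,3-dione; 11 dimethyl oxalate
Product: 13 3-[(2R)-2-(benzyloxy)pentadecyl]-2,5-dihydroxy-1,4-benzoquinone, via trioxo ester 12 (not isolated)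
Conditions: NaOMe (4 equiv), 11 (1.5 equiv), MeOH–THF, 0 °C (slow addition of 10), then 60 °C; then 1 M HCl
Reagents that add atoms: none
Why: Proposed new method: methoxide enolises the methyl terminus of the α-diketone, the enolate is C-acylated by dimethyl oxalate (crossed Claisen) to trioxo ester 12 held as its 1,3-diketonate, and a second enolisation at the α-methylene lets that carbon attack the remaining ester carbonyl; loss of methoxide gives cyclohexane-1,2,4,5-tetraone, whose bis-enol is 13. The closest known reaction types are the Claisen condensation of methyl ketones with dialkyl oxalates, oxalate-based Claisen–Dieckmann ring syntheses (cyclopentane-1,2,4-triones from dialkyl ketones) and the Fichter-type self-condensation of α-keto esters to 3,6-dialkyl-2,5-dihydroxybenzoquinones; what is new is an α-diketone as the four-carbon bis-nucleophile. The six-membered carbocycle closes by a 6-(enolexo)-exo-trig Dieckmann-type attack. No stereocentre is formed, and the existing one carries no leaving group β to either carbanion, so it should not be at risk. The step needs cross- over self-condensation and six-ring closure over other modes: excess non-enolisable, highly electrophilic oxalate with slow addition of 10 should favour the first, and in 12 the ketone carbonyls are masked as a diketonate so only the ester carbon stays electrophilic. The product should leave the equilibria as its doubly vinylogous carboxylate dianion, a thermodynamic sink that should drain reversible aldol by-products.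

**Step 6**
Reactants: 13 3-[(2R)-2-(benzyloxy)pentadecyl]-2,5-dihydroxy-1,4-benzoquinone
Product: 14 3-[(2R)-2-(benzyloxy)pentadecyl]-2-hydroxy-5-methoxy-1,4-benzoquinone
Conditions: MeOH, H2SO4 (cat.), 40 °C, stopped at the mono-ether
Reagents that add atoms: methanol, CO
Why: Acid-catalysed addition–elimination (Fischer-type etherification of a vinylogous carboxylic acid) should occur at the hydroxyl flanked by C6–H and not at the one crowded by the C3 side chain, and this mono-ether is also the thermodynamically preferred one.

**Step 7**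
Reactants: 14 3-[(2R)-2-(benzyloxy)pentadecyl]-2-hydroxy-5-methoxy-1,4-benzoquinone
Product: 16 2-hydroxy-3-[(2R)-2-hydroxypentadecyl]-5-methoxy-1,4-benzoquinone, via benzenetriol 15 (not isolated)
Conditions: H2 (1 atm), 10% Pd/C, EtOAc, rt; filter; then air, rt
Reagents that add atoms: none
Why: Hydrogenolysis cleaves the O–CH2Ph bond (not the C–O bond at the stereocentre) while reducing the quinone to the electron-rich benzenetriol, which should re-oxidise in air to the hydroxyquinone.

**Step 8**
Reactants: 16 2-hydroxy-3-[(2R)-2-hydroxypentadecyl]-5-methoxy-1,4-benzoquinone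
Product: 18 (2R)-1-(2-hydroxy-5-methoxy-3,6-dioxocyclohexa-1,4-dien-1-yl)pentadecan-2-yl acetate, via diacetate 17 (not isolated)
Conditions: Ac2O, pyridine, DMAP (cat.), CH2Cl2, 0 → 25 °C; then MeOH, rt
Reagents that add atoms: acetic anhydride, CC(=O)OC(C)=O
Why: DMAP-catalysed acylation acetylates both hydroxyls, and the quinonyl acetate, a vinylogous mixed anhydride, should then be cleaved selectively by DMAP/methanol while the secondary alkyl acetate stays, with retention at the stereocentre.

**Compound list**
1 | (R)-epichlorohydrin | ClC[C@H]1CO1 | starting material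
2 | dodecylmagnesium bromide | CCCCCCCCCCCC[Mg]Br | starting material
3 | (R)-1-chloropentadecan-2-ol (formed as its magnesium alkoxide) | ClC[C@H](O)CCCCCCCCCCCCC | intermediate
4 | (R)-2-tridecyloxirane | CCCCCCCCCCCCC[C@@H]1CO1 | intermediate
5 | 4-acetylmorpholine | CC(=O)N1CCOCC1 | starting material
6 | (R)-4-hydroxy-1-(morpholin-4-yl)heptadecan-1-one | CCCCCCCCCCCCC[C@H](CCC(=O)N1CCOCC1)O | intermediate
7 | (R)-4-(benzyloxy)-1-(morpholin-4-yl)heptadecan-1-one | CCCCCCCCCCCCC[C@H](CCC(=O)N1CCOCC1)OCc1ccccc1 | intermediate
8 | ethyl vinyl ether | C=COCC | starting material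
9 | (R)-6-(benzyloxy)-2-ethoxynonadec-1-en-3-one | CCCCCCCCCCCCC[C@H](CCC(=O)C(=C)OCC)OCc1ccccc1 | intermediate
10 | (R)-6-(benzyloxy)nonadecane-2,3-dione | CCCCCCCCCCCCC[C@H](CCC(=O)C(C)=O)OCc1ccccc1 | intermediate
11 | dimethyl oxalate | COC(=O)C(=O)OC | starting material
12 | methyl (R)-8-(benzyloxy)-2,4,5-trioxohenicosanoate | CCCCCCCCCCCCC[C@H](CCC(=O)C(=O)CC(=O)C(=O)OC)OCc1ccccc1 | intermediate
13 | 3-[(2R)-2-(benzyloxy)pentadecyl]-2,5-dihydroxy-1,4-benzoquinone | CCCCCCCCCCCCC[C@H](CC1=C(O)C(=O)C=C(O)C1=O)OCc1ccccc1 | intermediate
14 | 3-[(2R)-2-(benzyloxy)pentadecyl]-2-hydroxy-5-methoxy-1,4-benzoquinone | CCCCCCCCCCCCC[C@H](CC1=C(O)C(=O)C=C(OC)C1=O)OCc1ccccc1 | intermediate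
15 | 3-[(2R)-2-hydroxypentadecyl]-5-methoxybenzene-1,2,4-triol | CCCCCCCCCCCCC[C@H](Cc1c(O)c(O)cc(OC)c1O)O | intermediate
16 | 2-hydroxy-3-[(2R)-2-hydroxypentadecyl]-5-methoxy-1,4-benzoquinone | CCCCCCCCCCCCC[C@H](CC1=C(O)C(=O)C=C(OC)C1=O)O | intermediate
17 | (2R)-1-(2-acetoxy-5-methoxy-3,6-dioxocyclohexa-1,4-dien-1-yl)pentadecan-2-yl acetate | CCCCCCCCCCCCC[C@H](CC1=C(OC(C)=O)C(=O)C=C(OC)C1=O)OC(C)=O | intermediate
18 | (2R)-1-(2-hydroxy-5-methoxy-3,6-dioxocyclohexa-1,4-dien-1-yl)pentadecan-2-yl acetate | CCCCCCCCCCCCC[C@H](CC1=C(O)C(=O)C=C(OC)C1=O)OC(C)=O | target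

**Totals**
Total step count: 8. Longest linear sequence: 8 steps (1 → 18).

**Steps most likely to fail**

Step 5 (proposed new method). The diketone enolate may self-condense by aldol reaction, methoxide may add to the diketone and trigger a benzilic-ester-type rearrangement, or the sequence may stall after the first acylation. The fallback builds the side chain onto a ready-made arene using known reactions; it sets out from 4 and re-joins the route at 18. 1,2,4,5-Tetramethoxybenzene is lithiated (n-BuLi, THF, 0 °C) and the aryllithium opens 4 in the presence of BF3·OEt2 at −78 °C to give (R)-1-(2,3,5,6-tetramethoxyphenyl)pentadecan-2-ol F1. Ac2O/pyridine converts it into (R)-1-(2,3,5,6-tetramethoxyphenyl)pentadecan-2-yl acetate F2. Ceric ammonium nitrate in MeCN/H2O should oxidise F2 to (2R)-1-(2,5-dimethoxy-3,6-dioxocyclohexa-1,4-dien-1-yl)pentadecan-2-yl acetate F3, the same compound whichever para pair of methoxy groups is oxidised. Brief treatment with 70% HClO4 in dioxane should hydrolyse only the twisted methoxy group next to the side chain and give 18.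

Step 6. Regiocontrol may be lost or etherification may run on to the bis-ether. The fallback sets out from 13 and re-joins at 14. Both hydroxyls are methylated on purpose (TMSCHN2, MeOH/toluene, 0 °C) to give 3-[(2R)-2-(benzyloxy)pentadecyl]-2,5-dimethoxy-1,4-benzoquinone F4. Selective hydrolysis of the hindered C2 methoxy group with 70% HClO4 in dioxane should then give 14.

Step 2. The amide enolate may open the epoxide sluggishly, and the resulting alkoxide may lactonise with loss of morpholine. The fallback sets out from 4 and re-joins at 6. Dilithioacetate (acetic acid, 2 equiv LDA, THF, 40 °C) opens 4 to (R)-4-hydroxyheptadecanoic acid F5. Acid-catalysed lactonisation (TsOH, toluene) gives (R)-5-tridecyldihydrofuran-2(3H)-one F6. Aminolysis with morpholine/AlMe3 in CH2Cl2 should then give 6.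

**Further compounds**
F1 | step 5 | (R)-1-(2,3,5,6-tetramethoxyphenyl)pentadecan-2-ol | CCCCCCCCCCCCC[C@H](Cc1c(OC)c(OC)cc(OC)c1OC)O
F2 | step 5 | (R)-1-(2,3,5,6-tetramethoxyphenyl)pentadecan-2-yl acetate | CCCCCCCCCCCCC[C@H](Cc1c(OC)c(OC)cc(OC)c1OC)OC(C)=O
F3 | step 5 | (2R)-1-(2,5-dimethoxy-3,6-dioxocyclohexa-1,4-dien-1-yl)pentadecan-2-yl acetate | CCCCCCCCCCCCC[C@H](CC1=C(OC)C(=O)C=C(OC)C1=O)OC(C)=O
F4 | step 6 | 3-[(2R)-2-(benzyloxy)pentadecyl]-2,5-dimethoxy-1,4-benzoquinone | CCCCCCCCCCCCC[C@H](CC1=C(OC)C(=O)C=C(OC)C1=O)OCc1ccccc1
F5 | step 2 | (R)-4-hydroxyheptadecanoic acid | CCCCCCCCCCCCC[C@H](CCC(=O)O)O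
F6 | step 2 | (R)-5-tridecyldihydrofuran-2(3H)-one | CCCCCCCCCCCCC[C@@H]1CCC(=O)O1
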